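The ten-membered carbocycle (ring A) is disconnected at C1=C10. The oxirane (ring C) has C2 and C9 cis, so it maps onto a ring-cis C1=C10 olefin, the less strained arrangement in a ten-membered ring. Ring-closing metathesis joins the C1 vinyl and C10 methylene termini of a diene whose arms are held by the trans γ-lactone (ring B) at C6–C7 and the E C4=C5 olefin, closing ring A and fixing the olefin geometry in one operation. The precursor is a trans α-methylene lactone carrying the (E)-2-methylhexa-1,5-dienyl arm on C6 and, on C7, the C8-methacrylate arm ending in the C10 methylene and free C14 hydroxyl.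

Key step: step 15

Remarks: germacrane numbering (C1–C15) is used for atoms throughout; ring A is the ten-membered carbocycle, ring B the γ-lactone, ring C the oxirane.
Assumption: (S,S)-ProPhenol is taken to deliver the alkynyl group to the Si face of aldehyde 4; if the opposite sense is found, the (R,R) ligand is used instead.

Step 1
Reactants: 1 hex-1-en-5-yne
Product: 3 (E)-3-methylhepta-2,6-dien-1-ol, via alkenylalane 2 (not isolated)
Conditions: AlMe3, Cp2ZrCl2 (cat.), CH2Cl2, 0 °C to rt; then n-BuLi, (CH2O)n, THF, −78 °C to rt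
Reagents that add atoms: trimethylaluminium, C[Al](C)C; paraformaldehyde (formaldehyde unit), C=O
Why: Negishi carboalumination of the terminal alkyne (the isolated alkene reacts far more slowly) adds methyl and aluminium syn with aluminium on the terminal carbon, and the alanate traps formaldehyde with retention, so the C4=C5 olefin should form as the E isomer only.

Step 2
Reactants: 3 (E)-3-methylhepta-2,6-dien-1-ol
Product: 4 (E)-3-methylhepta-2,6-dienal
Conditions: MnO2, CH2Cl2, rt
Reagents that add atoms: none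
Why: Allylic oxidation with MnO2 is selective for the allylic alcohol and should leave the E olefin geometry and the terminal vinyl group unchanged.

Step 3
Reactants: 4 (E)-3-methylhepta-2,6-dienal; 5 methyl propiolate
Product: 7 methyl (4R,5E)-4-hydroxy-6-methyldeca-5,9-dien-2-ynoate, via zinc alkynylide 6 (not isolated)
Conditions: Me2Zn, (S,S)-ProPhenol (20 mol%), Ph3P=O (cat.), toluene, 4 °C
Reagents that add atoms: none
Why: Catalytic asymmetric alkynylation of an enal by a zinc alkynylide in the dinuclear zinc–ProPhenol pocket adds only 1,2 and should set C6 as R by Si-face delivery.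

Step 4
Reactants: 7 methyl (4R,5E)-4-hydroxy-6-methyldeca-5,9-dien-2-ynoate
Product: 8 methyl (4R,5E)-4-[(tert-butyldimethylsilyl)oxy]-6-methyldeca-5,9-dien-2-ynoate
Conditions: TBSOTf, 2,6-lutidine, CH2Cl2, −78 °C
Reagents that add atoms: tert-butyldimethylsilyl trifluoromethanesulfonate, CC(C)(C)[Si](C)(C)OS(=O)(=O)C(F)(F)F
Why: Silylation with a hindered non-nucleophilic base avoids conjugate addition to the ynoate and keeps the C6 oxygen from closing to a bis-allylic lactone that zerovalent palladium could ionize in steps 5 and 6.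

Step 5
Reactants: 8 methyl (4R,5E)-4-[(tert-butyldimethylsilyl)oxy]-6-methyldeca-5,9-dien-2-ynoate
Product: 10 methyl (2E,4R,5E)-4-[(tert-butyldimethylsilyl)oxy]-2-iodo-6-methyldeca-2,5,9-trienoate, via vinylstannane 9 (not isolated)
Conditions: Bu3SnH, PdCl2(PPh3)2 (cat.), THF, 0 °C; then I2, CH2Cl2, 0 °C
Reagents that add atoms: iodine, II
Why: Palladium-catalyzed hydrostannation of an ynoate is a syn addition that places tin on the carbon next to the ester (C11) and hydrogen on C7, and iododestannylation proceeds with retention, so C6 and the ester should end up cis across C7=C11.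

Step 6
Reactants: 10 methyl (2E,4R,5E)-4-[(tert-butyldimethylsilyl)oxy]-2-iodo-6-methyldeca-2,5,9-trienoate
Product: 11 methyl (2Z,4R,5E)-4-[(tert-butyldimethylsilyl)oxy]-2-(hydroxymethyl)-6-methyldeca-2,5,9-trienoate
Conditions: Bu3SnCH2OH, Pd(PPh3)4 (cat.), 1,4-dioxane, 80 °C
Reagents that add atoms: (tributylstannyl)methanol, OC[Sn](CCCC)(CCCC)CCCC
Why: Stille coupling transfers the hydroxymethyl group to the vinylic carbon with retention of olefin geometry, installing C13 on C11 while the silyl ether keeps C6–O inert to palladium.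

Step 7
Reactants: 11 methyl (2Z,4R,5E)-4-[(tert-butyldimethylsilyl)oxy]-2-(hydroxymethyl)-6-methyldeca-2,5,9-trienoate
Product: 13 (5R)-3-(hydroxymethyl)-5-[(1E)-2-methylhexa-1,5-dien-1-yl]furan-2(5H)-one, via dihydroxy ester 12 (not isolated)
Conditions: HF·pyridine, pyridine, THF, 0 °C to rt
Reagents that add atoms: none
Why: Desilylation frees the C6 hydroxyl, which sits cis to the ester and should close the butenolide by lactonization without touching the stereocenter.

Step 8
Reactants: 13 (5R)-3-(hydroxymethyl)-5-[(1E)-2-methylhexa-1,5-dien-1-yl]furan-2(5H)-one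
Product: 14 (5R)-3-(bromomethyl)-5-[(1E)-2-methylhexa-1,5-dien-1-yl]furan-2(5H)-one
Conditions: CBr4, PPh3, CH2Cl2, 0 °C
Reagents that add atoms: carbon tetrabromide, BrC(Br)(Br)Br
Why: The Appel reaction converts the primary allylic alcohol to the bromide under neutral conditions that spare the base-sensitive C6–H.

Step 9
Reactants: 15 3-bromo-2-(bromomethyl)prop-1-ene
Product: 16 1-({[2-(bromomethyl)prop-2-en-1-yl]oxy}methyl)-4-methoxybenzene
Conditions: 4-methoxybenzyl alcohol, NaH, THF, 0 °C to rt (15 in threefold excess)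
Reagents that add atoms: 4-methoxybenzyl alcohol, COc1ccc(CO)cc1
Why: Williamson etherification of a symmetrical bis-allylic dibromide used in excess should stop at the mono-ether.

Step 10
Reactants: 16 1-({[2-(bromomethyl)prop-2-en-1-yl]oxy}methyl)-4-methoxybenzene
Product: 18 3-{[(4-methoxybenzyl)oxy]methyl}but-3-en-1-ol, via allylzinc bromide 17 (not isolated)
Conditions: Zn dust, 37% aq. HCHO, THF/sat. aq. NH4Cl, rt
Reagents that add atoms: formaldehyde, C=O
Why: Aqueous Barbier allylation of formaldehyde gives the homoallylic alcohol, and because the allyl unit is symmetrical about C10 either terminus leads to the same product.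

Step 11
Reactants: 18 3-{[(4-methoxybenzyl)oxy]methyl}but-3-en-1-ol
Product: 19 3-{[(4-methoxybenzyl)oxy]methyl}but-3-enal
Conditions: Dess–Martin periodinane, pyridine, CH2Cl2, 0 °C; used at once
Reagents that add atoms: none
Why: Dess–Martin oxidation under buffered, non-basic conditions should give the β,γ-unsaturated aldehyde without moving the C10 methylene into conjugation, provided the aldehyde is used directly.

Step 12
Reactants: 14 (5R)-3-(bromomethyl)-5-[(1E)-2-methylhexa-1,5-dien-1-yl]furan-2(5H)-one; 19 3-{[(4-methoxybenzyl)oxy]methyl}but-3-enal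
Product: 21 (4R,5R)-4-[(1S)-1-hydroxy-3-{[(4-methoxybenzyl)oxy]methyl}but-3-en-1-yl]-3-methylidene-5-[(1E)-2-methylhexa-1,5-dien-1-yl]oxolan-2-one, via butenolide allylzinc bromide 20 (not isolated)
Conditions: Zn dust, THF/sat. aq. NH4Cl, 0 °C to rt
Reagents that add atoms: none
Why: In this Barbier allylation the allylzinc reacts at C7 (SE2′) on the face anti to the C6 dienyl group, giving the trans lactone, and through a Zimmerman–Traxler chair in which ring B locks C6 trans to the CH2Zn carbon and the aldehyde chain is equatorial, which should place C8–OH anti to C6, i.e. 8S.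

Step 13
Reactants: 21 (4R,5R)-4-[(1S)-1-hydroxy-3-{[(4-methoxybenzyl)oxy]methyl}but-3-en-1-yl]-3-methylidene-5-[(1E)-2-methylhexa-1,5-dien-1-yl]oxolan-2-one
Product: 22 (1S)-3-{[(4-methoxybenzyl)oxy]methyl}-1-{(2R,3R)-4-methylidene-2-[(1E)-2-methylhexa-1,5-dien-1-yl]-5-oxooxolan-3-yl}but-3-en-1-yl 2-methylprop-2-enoate
Conditions: methacrylic anhydride, Et3N, DMAP (cat.), CH2Cl2, 0 °C to rt
Reagents that add atoms: methacrylic anhydride, CC(=C)C(=O)OC(=O)C(C)=C
Why: DMAP-catalyzed acylation of the only free hydroxyl installs the C8 ester early, so that no acid or fluoride is needed after the acid-sensitive oxirane is in place.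

Step 14
Reactants: 22 (1S)-3-{[(4-methoxybenzyl)oxy]methyl}-1-{(2R,3R)-4-methylidene-2-[(1E)-2-methylhexa-1,5-dien-1-yl]-5-oxooxolan-3-yl}but-3-en-1-yl 2-methylprop-2-enoate
Product: 23 (1S)-3-(hydroxymethyl)-1-{(2R,3R)-4-methylidene-2-[(1E)-2-methylhexa-1,5-dien-1-yl]-5-oxooxolan-3-yl}but-3-en-1-yl 2-methylprop-2-enoate
Conditions: DDQ, CH2Cl2/pH 7 buffer, 0 °C
Reagents that add atoms: none
Why: Oxidative cleavage of the 4-methoxybenzyl ether by DDQ starts with benzylic hydride abstraction and should leave the esters, the lactone and all olefins untouched.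

Step 15
Reactants: 23 (1S)-3-(hydroxymethyl)-1-{(2R,3R)-4-methylidene-2-[(1E)-2-methylhexa-1,5-dien-1-yl]-5-oxooxolan-3-yl}but-3-en-1-yl 2-methylprop-2-enoate
Product: 24 (1(10)E,4E,6R,7R,8S)-14-hydroxy-8-(methacryloyloxy)germacra-1(10),4,11(13)-trien-12,6-olide (C9 and C2 cis on C1=C10)
Conditions: second-generation Hoveyda–Grubbs catalyst RuCl2(SIMes)(=CH-C6H4-2-OiPr) (10 mol%), 1,4-benzoquinone (20 mol%), toluene (1 mM), 80 °C, argon sparge
Reagents that add atoms: none
Why: The ruthenium carbene first exchanges onto the monosubstituted C1 vinyl group, the C1 alkylidene adds across the C10 methylene through a ruthenacyclobutane, and cycloreversion releases ring A with the new C1=C10 bond while the ruthenium methylidene gives ethene. This is ring-closing olefin metathesis to a trisubstituted olefin in a medium ring, a known reaction class, helped here by the free allylic C14 hydroxyl. Ring A closes by union of the two chain termini in the endo sense, both new sp2 carbons lying in the ring, and no stereocenter is created. The step needs site selectivity and ring-cis geometry: the C11=C13 and methacryloyl olefins are 1,1-disubstituted and conjugated to carbonyl groups, the trisubstituted C4=C5 olefin could only close a cyclobutene, and high dilution should suppress dimerization. The trans lactone (ring B) and the E C4=C5 olefin turn the two arms toward each other, and a ten-membered ring should accommodate the trisubstituted olefin best with C9 and C2 cis (E by CIP because of C14), the arrangement the oxirane needs. 1,4-Benzoquinone should suppress ruthenium hydride isomerization of the allylic alcohol.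

Step 16
Reactants: 24 (1(10)E,4E,6R,7R,8S)-14-hydroxy-8-(methacryloyloxy)germacra-1(10),4,11(13)-trien-12,6-olide
Product: 25 (1R,4E,6R,7R,8S,10R)-1,10-epoxy-14-hydroxy-8-(methacryloyloxy)germacra-4,11(13)-dien-12,6-olide
Conditions: Ti(OiPr)4 (20 mol%), D-(−)-diethyl tartrate (24 mol%), t-BuOOH (anhydrous, in decane), 4 Å molecular sieves, CH2Cl2, −20 °C
Reagents that add atoms: tert-butyl hydroperoxide, CC(C)(C)OO
Why: In this Sharpless asymmetric epoxidation the C14 hydroxyl binds the titanium–tartrate complex so that only C1=C10 is oxidized, and the D-(−) tartrate should deliver oxygen to the face that gives the (1R,10R) oxirane (the L-(+) ester would give 1S,10S), with the cis relation of C9 and C2 carried over from the olefin.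

Step 17
Reactants: 25 (1R,4E,6R,7R,8S,10R)-1,10-epoxy-14-hydroxy-8-(methacryloyloxy)germacra-4,11(13)-dien-12,6-olide
Product: 26 (1R,4E,6R,7R,8S,10R)-14-acetoxy-1,10-epoxy-8-(methacryloyloxy)germacra-4,11(13)-dien-12,6-olide (CNP0150481.4)
Conditions: Ac2O, pyridine, DMAP (cat.), CH2Cl2, 0 °C
Reagents that add atoms: acetic anhydride, CC(=O)OC(C)=O
Why: Acylation of the primary epoxy alcohol under mild basic conditions should neither open the oxirane nor affect the other esters.

Compound list
1 | hex-1-en-5-yne | C#CCCC=C | starting material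
2 | (E)-dimethyl(2-methylhexa-1,5-dien-1-yl)aluminium (alkenylalane) | C[Al](C)/C=C(\C)CCC=C | intermediate (not isolated)
3 | (E)-3-methylhepta-2,6-dien-1-ol | OC/C=C(\C)CCC=C | intermediate
4 | (E)-3-methylhepta-2,6-dienal | O=C/C=C(\C)CCC=C | intermediate
5 | methyl propiolate | C#CC(=O)OC | starting material
6 | methyl 3-(methylzincio)prop-2-ynoate (zinc alkynylide) | C[Zn]C#CC(=O)OC | intermediate (not isolated)
7 | methyl (4R,5E)-4-hydroxy-6-methyldeca-5,9-dien-2-ynoate | COC(=O)C#C[C@H](O)/C=C(\C)CCC=C | intermediate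
8 | methyl (4R,5E)-4-[(tert-butyldimethylsilyl)oxy]-6-methyldeca-5,9-dien-2-ynoate | COC(=O)C#C[C@H](O[Si](C)(C)C(C)(C)C)/C=C(\C)CCC=C | intermediate
9 | methyl (2E,4R,5E)-4-[(tert-butyldimethylsilyl)oxy]-6-methyl-2-(tributylstannyl)deca-2,5,9-trienoate (vinylstannane) | COC(=O)/C([Sn](CCCC)(CCCC)CCCC)=C\[C@H](O[Si](C)(C)C(C)(C)C)/C=C(\C)CCC=C | intermediate (not isolated)
10 | methyl (2E,4R,5E)-4-[(tert-butyldimethylsilyl)oxy]-2-iodo-6-methyldeca-2,5,9-trienoate | COC(=O)/C(I)=C\[C@H](O[Si](C)(C)C(C)(C)C)/C=C(\C)CCC=C | intermediate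
11 | methyl (2Z,4R,5E)-4-[(tert-butyldimethylsilyl)oxy]-2-(hydroxymethyl)-6-methyldeca-2,5,9-trienoate | COC(=O)/C(CO)=C\[C@H](O[Si](C)(C)C(C)(C)C)/C=C(\C)CCC=C | intermediate
12 | methyl (2Z,4R,5E)-4-hydroxy-2-(hydroxymethyl)-6-methyldeca-2,5,9-trienoate (dihydroxy ester) | COC(=O)/C(CO)=C\[C@H](O)/C=C(\C)CCC=C | intermediate (not isolated)
13 | (5R)-3-(hydroxymethyl)-5-[(1E)-2-methylhexa-1,5-dien-1-yl]furan-2(5H)-one | OCC1=C[C@@H](/C=C(\C)CCC=C)OC1=O | intermediate
14 | (5R)-3-(bromomethyl)-5-[(1E)-2-methylhexa-1,5-dien-1-yl]furan-2(5H)-one | BrCC1=C[C@@H](/C=C(\C)CCC=C)OC1=O | intermediate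
15 | 3-bromo-2-(bromomethyl)prop-1-ene | C=C(CBr)CBr | starting material
16 | 1-({[2-(bromomethyl)prop-2-en-1-yl]oxy}methyl)-4-methoxybenzene | C=C(CBr)COCc1ccc(OC)cc1 | intermediate
17 | bromo{2-[(4-methoxybenzyloxy)methyl]prop-2-en-1-yl}zinc (allylzinc bromide) | Br[Zn]CC(=C)COCc1ccc(OC)cc1 | intermediate (not isolated)
18 | 3-{[(4-methoxybenzyl)oxy]methyl}but-3-en-1-ol | OCCC(=C)COCc1ccc(OC)cc1 | intermediate
19 | 3-{[(4-methoxybenzyl)oxy]methyl}but-3-enal | O=CCC(=C)COCc1ccc(OC)cc1 | intermediate
20 | bromo({(5R)-5-[(1E)-2-methylhexa-1,5-dien-1-yl]-2-oxo-2,5-dihydrofuran-3-yl}methyl)zinc (butenolide allylzinc bromide) | Br[Zn]CC1=C[C@@H](/C=C(\C)CCC=C)OC1=O | intermediate (not isolated)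
21 | (4R,5R)-4-[(1S)-1-hydroxy-3-{[(4-methoxybenzyl)oxy]methyl}but-3-en-1-yl]-3-methylidene-5-[(1E)-2-methylhexa-1,5-dien-1-yl]oxolan-2-one (6R,7R,8S; trans lactone) | O[C@@H](CC(=C)COCc1ccc(OC)cc1)[C@H]1C(=C)C(=O)O[C@@H]1/C=C(\C)CCC=C | intermediate
22 | (1S)-3-{[(4-methoxybenzyl)oxy]methyl}-1-{(2R,3R)-4-methylidene-2-[(1E)-2-methylhexa-1,5-dien-1-yl]-5-oxooxolan-3-yl}but-3-en-1-yl 2-methylprop-2-enoate | C=C(C)C(=O)O[C@@H](CC(=C)COCc1ccc(OC)cc1)[C@H]1C(=C)C(=O)O[C@@H]1/C=C(\C)CCC=C | intermediate
23 | (1S)-3-(hydroxymethyl)-1-{(2R,3R)-4-methylidene-2-[(1E)-2-methylhexa-1,5-dien-1-yl]-5-oxooxolan-3-yl}but-3-en-1-yl 2-methylprop-2-enoate (metathesis precursor) | C=C(C)C(=O)O[C@@H](CC(=C)CO)[C@H]1C(=C)C(=O)O[C@@H]1/C=C(\C)CCC=C | intermediate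
24 | (1(10)E,4E,6R,7R,8S)-14-hydroxy-8-(methacryloyloxy)germacra-1(10),4,11(13)-trien-12,6-olide (metathesis product) | C=C(C)C(=O)O[C@H]1C/C(CO)=C\CC/C(C)=C/[C@H]2OC(=O)C(=C)[C@H]12 | intermediate
25 | (1R,4E,6R,7R,8S,10R)-1,10-epoxy-14-hydroxy-8-(methacryloyloxy)germacra-4,11(13)-dien-12,6-olide | C=C(C)C(=O)O[C@H]1C[C@]2(CO)O[C@@H]2CC/C(C)=C/[C@H]2OC(=O)C(=C)[C@H]12 | intermediate
26 | (1R,4E,6R,7R,8S,10R)-14-acetoxy-1,10-epoxy-8-(methacryloyloxy)germacra-4,11(13)-dien-12,6-olide | C=C(C)C(=O)O[C@H]1C[C@]2(COC(C)=O)O[C@@H]2CC/C(C)=C/[C@H]2OC(=O)C(=C)[C@H]12 | target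

Total step count: 17. Longest linear sequence: 14 steps (steps 1–8, then 12–17).

Steps most likely to fail

Step 15 (ring closure). Intermolecular metathesis, or the methacryloyl olefin being drawn into metathesis, may outrun closure of the strained ring. The fallback carries C8 as a silyl ether through the ring closure and acylates last. It sets out from 21: TBSOTf/2,6-lutidine gives the C8 tert-butyldimethylsilyl ether F1. DDQ then frees C14 to give the silyl-protected diene F2. The metathesis conditions of step 15 give the ten-membered dienyl lactone with C8 silyl ether F3. Ti(OiPr)4/D-(−)-diethyl tartrate/t-BuOOH gives the silyl-protected epoxy alcohol F4, and Ac2O/pyridine gives its C14 acetate F5. TBAF buffered with AcOH (THF, 0 °C) gives the C8 alcohol F6, and methacrylic anhydride/DMAP converts it to 26, where the fallback rejoins the route.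

Step 12 (fragment union). Addition through a non-chair arrangement would set C8 with the wrong configuration and give the C8-epimeric alcohol F7. The fallback is a Mitsunobu esterification of F7 with methacrylic acid (PPh3, DIAD, toluene, 0 °C), which inverts C8 while installing the ester. It sets out from 14 and 19 (which give F7 under the conditions of step 12) and comes back at 22.

Step 16 (epoxidation). Oxygen transfer may be slow or poorly face-selective if the bulky titanium–tartrate complex is mismatched with the conformation of ring A. The fallback is hydroxyl-directed epoxidation with VO(acac)2 and t-BuOOH in CH2Cl2 at 0 °C, which gives up reagent control and relies on delivery from the C14 hydroxyl to the outer face of the ring olefin. It sets out from 24 and returns at 25; new compounds: none F0.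

Further compounds
F1 | step 15 | C8 tert-butyldimethylsilyl ether of 21 (C14 4-methoxybenzyl ether) | CC(C)(C)[Si](C)(C)O[C@@H](CC(=C)COCc1ccc(OC)cc1)[C@H]1C(=C)C(=O)O[C@@H]1/C=C(\C)CCC=C
F2 | step 15 | silyl-protected diene with free C14 hydroxyl | CC(C)(C)[Si](C)(C)O[C@@H](CC(=C)CO)[C@H]1C(=C)C(=O)O[C@@H]1/C=C(\C)CCC=C
F3 | step 15 | ten-membered dienyl lactone with C8 silyl ether and free C14 hydroxyl | CC(C)(C)[Si](C)(C)O[C@H]1C/C(CO)=C\CC/C(C)=C/[C@H]2OC(=O)C(=C)[C@H]12
F4 | step 15 | (1R,10R)-1,10-epoxy-14-hydroxy lactone with C8 silyl ether | CC(C)(C)[Si](C)(C)O[C@H]1C[C@]2(CO)O[C@@H]2CC/C(C)=C/[C@H]2OC(=O)C(=C)[C@H]12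
F5 | step 15 | (1R,10R)-14-acetoxy-1,10-epoxy lactone with C8 silyl ether | CC(C)(C)[Si](C)(C)O[C@H]1C[C@]2(COC(C)=O)O[C@@H]2CC/C(C)=C/[C@H]2OC(=O)C(=C)[C@H]12
F6 | step 15 | (1R,10R)-14-acetoxy-1,10-epoxy-8-hydroxy lactone | O[C@H]1C[C@]2(COC(C)=O)O[C@@H]2CC/C(C)=C/[C@H]2OC(=O)C(=C)[C@H]12
F7 | step 12 | C8 epimer of 21, (4R,5R)-4-[(1R)-1-hydroxy-3-{[(4-methoxybenzyl)oxy]methyl}but-3-en-1-yl]-3-methylidene-5-[(1E)-2-methylhexa-1,5-dien-1-yl]oxolan-2-one | O[C@H](CC(=C)COCc1ccc(OC)cc1)[C@H]1C(=C)C(=O)O[C@@H]1/C=C(\C)CCC=C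
F0 | step 16 | none | none
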